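Read the zeta run at 40.0 min and again at 80.0 min: the time doubles and target grows 3.71-fold, and the epsilon run gives 3.77-fold over the same times. Target therefore follows the square of time, so the rate climbs in step with time, as if working catalyst were released steadily from the precatalyst.

| flask | starting material | second substrate | reagent | precatalyst | remark |
|---|---|---|---|---|---|
| alpha | 5 mM | 1 equiv | 0.90 equiv | 5 mol% | run made earlier |
| epsilon | 20 mM | 1 equiv | 0.90 equiv | 5 mol% | run made earlier |
| zeta | 10 mM | 0.50 equiv | 0.90 equiv | 5 mol% | run made earlier |
| flask | 10 mM | 1.00 equiv | 0.900 equiv | 5 mol% |  |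

| run | time / min | target / % | starting material / % |
|---|---|---|---|
| alpha | 10.0 | 0 | 100.8 |
| alpha | 20.0 | 1.4 | 98.5 |
| alpha | 30.0 | 2.8 | 96.4 |
| alpha | 40.0 | 2.9 | 94.6 |
| alpha | 50.0 | 8.0 | 92.3 |
| alpha | 60.0 | 9.9 | 91.8 |
| alpha | 80.0 | 15.9 | 83.3 |
| epsilon | 4.00 | 0 | 100.0 |
| epsilon | 12.0 | 1.3 | 97.6 |
| epsilon | 20.0 | 1.8 | 97.7 |
| epsilon | 30.0 | 4.3 | 96.5 |
| epsilon | 40.0 | 6.4 | 94.2 |
| epsilon | 60.0 | 13.3 | 86.2 |
| epsilon | 80.0 | 24.1 | 76.8 |
| zeta | 15.0 | 1.6 | 98.5 |
| zeta | 30.0 | 6.4 | 94.0 |
| zeta | 40.0 | 8.5 | 90.4 |
| zeta | 60.0 | 20.2 | 80.1 |
| zeta | 80.0 | 31.5 | 66.3 |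

(readings scatter by 1 percentage point)



* factor on the rate of making target when 30% of the starting material are converted if reagent is charged twice over
* factor on the rate when 30% of the starting material are converted if precatalyst is charged at 1 mol% instead

Keep the ledger on the reagent, the limiting reagent at 0.900 equiv, with 9.00 mM charged to the flask. A conversion of 30% books 3.00 mM to target, a third of the charge, and leaves at most 6.00 mM; reagent was never read, so another taker cannot be excluded and this entry stays open. With the charge doubled, at most 15.0 mM remains at that conversion; with target entered as the one taker, that is 2.50 times as much. All the earlier runs held the reagent at the same equivalents, so they give no order for it. Take dbl as lying between 1, if turnover ignores reagent, and 1.77, if the rate follows it and the conversion comes sooner.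

Now define the arrival stretch, the factor by which the time to a fixed conversion lengthens when the precatalyst load falls. If target grows as load times the square of time, going from 5 mol% to 1 mol% gives 2.24. The rate at a fixed conversion falls by the same factor, so my ratio is 0.446.

The forecast gives 1.35 and 0.42, the second lower than my figure, and notes that "Reagent was never varied independently".

The flask gives 1.20 for dbl and 0.342 for ratio.

    starting material + free catalyst ⇌ catalyst intermediate A (K = 2800 L mol⁻¹, k = 350 L mol⁻¹ min⁻¹)
    second substrate + free catalyst ⇌ catalyst intermediate B (K = 1200 L mol⁻¹, k = 1200 L mol⁻¹ min⁻¹)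
    reagent + catalyst intermediate B → free catalyst + second product (k = 12.0 L mol⁻¹ min⁻¹)
    reagent + catalyst intermediate A → free catalyst + target (k = 360 L mol⁻¹ min⁻¹)
    precatalyst → free catalyst (k = 0.00590 min⁻¹)

In the 1 mol% flask, precatalyst is still 20.4% of the catalyst at that conversion, which puts arrival at 4.49 h, later than the 3.90 h that the stretch gives from 1.74 h. The released share there is 79.6%, against 46.0% in this flask, so load times released share stands at 0.346 of this flask's value.

The earlier runs and the new flask are simulated from invented constants; noise was put on by code.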